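## Analysis of the target

The target is a monocyclic 1,4-benzoquinone with a methoxy group at C2 and a tridecyl chain at C6; C3 and C5 carry hydrogen, so the C1 carbonyl lies between the two substituted carbons. The chain is attached through its C1' methylene, and C2' carries an acetoxy group, a hydrogen and the undecyl residue (C3' to C13'). C2' is the only stereocentre (R), so only absolute configuration has to be controlled. The quinone is the sensitive part: it is reduced by hydrogen on palladium and by low-valent metals, its methoxy enone is a vinylogous ester open to nucleophiles, and it acidifies C1', from which base can expel the C2' acetate as acetic acid. The stereocentre is hard because its two carbon substituents are both methylene groups (CH2-aryl and CH2-alkyl), which an asymmetric ketone reduction can hardly tell apart. The strategy rests on C2' having the oxidation level of an aldehyde carbon: the carbonyl of an arylacetaldehyde can take up acetyl bromide to place OAc and Br on C2', and the bromine is then exchanged for the undecyl carbon, so the C2'-C3' bond is made at the stereocentre with the acetate already on it. The ring supports this, because a 2-methoxy-6-alkyl quinone is what para oxidation of a 3-methoxy-5-alkylphenol gives: the position para to the hydroxyl lies between the methoxy carbon and the chain-bearing carbon.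

## Retrosynthetic reasoning

**12 to 11.** The C1 carbonyl oxygen is removed first, which leads back to phenol 11. The quinone cannot be carried through organozinc chemistry, low-valent nickel or hydrogenation, so it is made last. The forward oxidation has to attack the one ring carbon para to the hydroxyl and has to stay near neutral, so that the acetate is neither hydrolysed nor eliminated.

**11 to 10.** The phenol is masked as the benzyl ether 10. This group withstands base, dilute acid, a catalytic Lewis acid in the cold and organozinc reagents. Its removal by hydrogenolysis leaves the acetate alone, because the acetate sits on a homobenzylic carbon and not on a benzylic one.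

**10 to 9 and 7.** The C2'-C3' bond is cut at the stereocentre, giving the racemic bromo acetate 9 and undecylzinc bromide 7. Cutting the other carbinol bond, C1'-C2', would call for a benzylic organometallic on an electron-rich ring, which is prone to homocoupling. The chosen cut uses a plain primary alkylzinc and an electrophile that comes from the commercial arene. One step then forms a skeletal bond, sets the stereocentre and carries the acetate of the target. The forward reaction has to convert both enantiomers of 9 into one enantiomer of 10 with a chiral nickel catalyst, and has to outrun loss of HBr from 9.

**9 to 5 and 8.** The C-Br and C-OAc bonds at C2' are traced to addition of acetyl bromide 8 across the carbonyl of the arylacetaldehyde 5. The new centre is formed racemic, which is all the coupling asks for.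

**7 to 6.** The carbon-zinc bond comes from direct metal insertion into 1-bromoundecane 6.

**5 to 4 to 3.** The C1'-C2' bond is traced to a one-carbon Wittig homologation of aldehyde 3. The resulting enol ether 4 is unmasked to 5 by acid hydrolysis. This is done late, because arylacetaldehydes do not store well.

**3 to 1 and 2.** The benzyl ether is cut to the commercial phenol aldehyde 1 and benzyl bromide 2.

## Alternatives that were turned down

**Alternative 1: aldol aromatisation of a triketo ester.**
- Disconnection: the ring is opened between the chain-bearing carbon (quinone C6) and its CH neighbour (quinone C5), back to the linear triketo ester A2, which carries the stereocentre as a silyl ether.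
- Forward key step: mild base lets the C2 methylene of A2 add to the C7 ketone; dehydration and enolisation give the resorcylate A1.
- For it: the ring forms in a biomimetic way, and the carbinol of A2 can come from asymmetric hydrogenation of a beta-keto ester, a more dependable source of configuration than an enantioconvergent coupling on a new electrophile. On that point this alternative is stronger.
- Against it: polyketo esters are awkward to assemble and can cyclise in other modes (pyrone formation, Claisen-type closure). The silyloxy group of A2 is beta to the C7 ketone and can be eliminated by the base that triggers the aldol. A1 still needs selective methylation of one of two phenols, removal of the ester carbon, exchange of silyl ether for acetate, and the final oxidation.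
- Comparison: it builds a benzene ring that can be bought with the right oxygen pattern, and needs several more steps after its key step, where the chosen route needs two. The chosen route offers a short, convergent sequence and places the final ester in the stereo-defining step.

**Alternative 2: cyclobutenone benzannulation.**
- Disconnection: two ring bonds (quinone C3-C4 and C1-C2) are cut, giving the cyclobutenone A4 and methoxyethyne A5.
- Forward key step: heating opens A4 to a vinylketene, which adds A5 by [2+2] cycloaddition; 4π opening and 6π closure of the adduct, then tautomerisation, give phenol A3, which is the same compound as 11.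
- For it: the mechanism fixes the 1,3,5 pattern, the phenol arrives free and no protecting group is needed, so it is one step shorter after its key step. From A3 onwards the two routes are equal.
- Against it: the stereocentre is not made in the key step, so A4 needs its own asymmetric synthesis and a multistep cyclobutenone construction. In A4 the acetate is beta to a methylene activated by the enone and can be lost on heating. A5 is volatile, unstable and has to be prepared.
- Comparison: the effort goes into making an arene that is commercially available. The chosen route reaches 11 from a commercial arene and sets the stereocentre in the same step that joins the two fragments.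

**Alternative 3: lithiation-borylation.**
- Disconnection: the side-chain C1'-C2' bond is cut, giving the benzylic pinacol boronate A8 and the carbamate A7 of dodecanol.
- Forward key step: A7 is deprotonated enantioselectively next to oxygen by an alkyllithium paired with a chiral diamine; the lithiated carbamate adds to A8, and 1,2-migration of the benzyl group from boron to carbon with loss of the carbamate gives the secondary boronic ester A6.
- For it: the stereochemical course is reagent-controlled and well understood, and primary alkyl carbamates with primary boronic esters lie in the centre of the scope. On predictability of the configuration this alternative is stronger.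
- Against it: it needs a stoichiometric chiral diamine and an alkyllithium at low temperature. A8 has to be made in several steps from aldehyde 3. A6 still needs oxidation of the C-B bond and acetylation before it meets the chosen route at 10.
- Comparison: it costs roughly three more steps. The chosen route uses a catalytic amount of the chirality source and forms the acetate-bearing stereocentre directly, at the price of a less certain enantioselectivity.

Key step: step 6

Assumption: the sense of induction of a given bis(oxazoline) enantiomer with this electrophile is not predicted here; the route uses the enantiomer that gives the R acetate, and the mirror-image ligand is taken if a test coupling shows the opposite sense.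

## Route

Step 1
Reactants: 1 3-hydroxy-5-methoxybenzaldehyde; 2 benzyl bromide
Product: 3 3-(benzyloxy)-5-methoxybenzaldehyde
Conditions: K2CO3, DMF, rt
Reagents that add atoms: none
Why: Williamson ether synthesis; the phenoxide formed with K2CO3 displaces bromide from 2 by SN2, and the aldehyde is not touched.

Step 2
Reactants: 3 3-(benzyloxy)-5-methoxybenzaldehyde
Product: 4 1-(benzyloxy)-3-methoxy-5-(2-methoxyethenyl)benzene (E/Z mixture)
Conditions: Ph3P(CH2OMe)Cl, KOtBu, THF, 0 °C to rt
Reagents that add atoms: (methoxymethyl)triphenylphosphonium chloride, COC[P+](c1ccccc1)(c1ccccc1)c1ccccc1.[Cl-]
Why: Wittig reaction of the methoxymethylene ylide with an aromatic aldehyde; the alkene geometry does not matter because both isomers hydrolyse to the same aldehyde.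

Step 3
Reactants: 4 1-(benzyloxy)-3-methoxy-5-(2-methoxyethenyl)benzene
Product: 5 2-[3-(benzyloxy)-5-methoxyphenyl]acetaldehyde
Conditions: 2 M aq. HCl, THF, 50 °C
Reagents that add atoms: water, O
Why: Acid-catalysed enol ether hydrolysis; protonation at the benzylic carbon, addition of water to the oxocarbenium ion and loss of methanol give the aldehyde, and the aryl benzyl and aryl methyl ethers are stable to dilute acid. The aldehyde is taken on without storage.

Step 4
Reactants: 6 1-bromoundecane
Product: 7 undecylzinc bromide (solution in DMA, titrated)
Conditions: Zn dust, I2 (cat.), DMA, 70 °C
Reagents that add atoms: zinc, [Zn]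
Why: Direct insertion of iodine-activated zinc into a primary C-Br bond in a polar aprotic solvent; this is a standard preparation of alkylzinc bromides for Negishi coupling.

Step 5
Reactants: 5 2-[3-(benzyloxy)-5-methoxyphenyl]acetaldehyde; 8 acetyl bromide
Product: 9 rac-2-[3-(benzyloxy)-5-methoxyphenyl]-1-bromoethyl acetate
Conditions: AcBr, ZnBr2 (cat.), CH2Cl2, −20 °C; volatiles removed cold, crude used at once
Reagents that add atoms: none
Why: Lewis-acid-catalysed addition of an acyl bromide across an aldehyde carbonyl; the oxygen is acylated and bromide adds to the oxocarbenium carbon. Low temperature and a catalytic amount of ZnBr2 keep ring acylation, ether cleavage and loss of HBr slow, and the racemic centre is what the next step needs.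

Step 6
Reactants: 9 rac-2-[3-(benzyloxy)-5-methoxyphenyl]-1-bromoethyl acetate; 7 undecylzinc bromide
Product: 10 (2R)-1-[3-(benzyloxy)-5-methoxyphenyl]tridecan-2-yl acetate
Conditions: NiBr2·diglyme (10 mol %), chiral bis(oxazoline) ligand of the Ph-BOX type (12 mol %), THF/DMA, −10 °C
Reagents that add atoms: none
Why: This is a nickel-catalysed enantioconvergent Negishi alkyl-alkyl coupling; the closest known reaction type is the coupling of racemic 1-haloalkyl esters with primary alkylzinc halides, of which the beta-aryl electrophile 9 is a new member. The organozinc reduces the divalent nickel salt and transmetalates to a ligand-bound undecylnickel species, and a low-valent nickel complex abstracts bromine from either enantiomer of 9 to give the planar 1-acetoxy-2-arylethyl radical, so the racemate converges on one intermediate. The chiral undecylnickel complex captures this radical to give a trivalent dialkylnickel species, and reductive elimination forms the C2-C3 bond. No ring is closed. The new C2 stereocentre is controlled by the bis(oxazoline) ligand on nickel, which reads the radical through its coordinating acetoxy carbonyl and so has to distinguish OAc, CH2Ar and H, not two methylene groups. The step needs enantioselection and C-C bond formation to win over beta-hydride elimination or HBr loss to the styryl acetate and over homocoupling; the chelating ester, the low temperature and the immediate use of 9 serve this. The aryl ethers and the ester are inert to an alkylzinc halide, and the substrate has no aryl halide or other reducible group.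

Step 7
Reactants: 10 (2R)-1-[3-(benzyloxy)-5-methoxyphenyl]tridecan-2-yl acetate
Product: 11 (2R)-1-(3-hydroxy-5-methoxyphenyl)tridecan-2-yl acetate
Conditions: H2 (1 atm), Pd/C, EtOAc, rt
Reagents that add atoms: none
Why: Catalytic hydrogenolysis of the benzylic C-O bond of the aryl benzyl ether; the acetate is on a homobenzylic carbon and is not cleaved, the stereocentre is not involved, and the freed phenol is too far from the ester for acyl transfer.

Step 8
Reactants: 11 (2R)-1-(3-hydroxy-5-methoxyphenyl)tridecan-2-yl acetate
Product: 12 (2R)-1-(5-methoxy-3,6-dioxocyclohexa-1,4-dien-1-yl)tridecan-2-yl acetate (target)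
Conditions: (KSO3)2NO, KH2PO4 buffer, acetone/H2O, 0 °C to rt
Reagents that add atoms: potassium nitrosodisulfonate, [K+].[K+].[O-]S(=O)(=O)N([O])S(=O)(=O)[O-]
Why: Teuber oxidation; the nitroxyl radical removes the phenolic hydrogen, a second equivalent couples at the free para carbon between the methoxy carbon and the chain-bearing carbon, and loss of imidodisulfonate gives the para-quinone. The near-neutral buffer protects the acetate from hydrolysis and elimination, and C2' is not touched.

## Compound list

1 | 3-hydroxy-5-methoxybenzaldehyde | COc1cc(O)cc(C=O)c1 | starting material
2 | benzyl bromide | BrCc1ccccc1 | starting material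
3 | 3-(benzyloxy)-5-methoxybenzaldehyde | COc1cc(OCc2ccccc2)cc(C=O)c1 | intermediate
4 | 1-(benzyloxy)-3-methoxy-5-(2-methoxyethenyl)benzene (E/Z mixture) | COC=Cc1cc(OC)cc(OCc2ccccc2)c1 | intermediate
5 | 2-[3-(benzyloxy)-5-methoxyphenyl]acetaldehyde | O=CCc1cc(OC)cc(OCc2ccccc2)c1 | intermediate
6 | 1-bromoundecane | CCCCCCCCCCCBr | starting material
7 | undecylzinc bromide | CCCCCCCCCCC[Zn]Br | intermediate
8 | acetyl bromide | CC(Br)=O | starting material
9 | rac-2-[3-(benzyloxy)-5-methoxyphenyl]-1-bromoethyl acetate | CC(=O)OC(Br)Cc1cc(OC)cc(OCc2ccccc2)c1 | intermediate
10 | (2R)-1-[3-(benzyloxy)-5-methoxyphenyl]tridecan-2-yl acetate | CCCCCCCCCCC[C@H](Cc1cc(OC)cc(OCc2ccccc2)c1)OC(C)=O | intermediate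
11 | (2R)-1-(3-hydroxy-5-methoxyphenyl)tridecan-2-yl acetate | CCCCCCCCCCC[C@H](Cc1cc(O)cc(OC)c1)OC(C)=O | intermediate
12 | (2R)-1-(5-methoxy-3,6-dioxocyclohexa-1,4-dien-1-yl)tridecan-2-yl acetate | CCCCCCCCCCC[C@H](CC1=CC(=O)C=C(OC)C1=O)OC(C)=O | target

## Step count and risk

Total step count: 8. Longest linear sequence: 7 steps (steps 1, 2, 3, 5, 6, 7, 8); step 4 is a one-step side branch.

**Step 6 (key step).** The beta-aryl electrophile may lose HBr or undergo beta-hydride elimination toward the styryl acetate faster than it couples. Enantioselection may also be lower than for purely aliphatic members, because the CH2Ar group is a new steric and electronic partner for the ligand pocket. Fallback, from 6 and 5 back to 10: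
- Bromide 6 is converted with Mg in THF into undecylmagnesium bromide F1.
- F1 is transmetalated with ZnCl2 (0.5 equiv) and freed of magnesium salts to give diundecylzinc F2.
- F2 is added to aldehyde 5 in toluene at −20 °C with Ti(OiPr)4 and a catalytic chiral trans-cyclohexane-1,2-diyl bis(trifluoromethanesulfonamide), a catalytic enantioselective dialkylzinc addition, to give (2R)-1-[3-(benzyloxy)-5-methoxyphenyl]tridecan-2-ol F3. Here the catalyst only has to differentiate the two faces of an aldehyde.
- Acetylation of F3 with Ac2O, pyridine and catalytic DMAP gives 10.

**Step 5.** The electron-rich dialkoxyarene can be acylated on the ring, the benzyl ether can be cleaved by the acyl bromide and Lewis acid, and the product can lose HBr on warming or concentration. Fallback, from 5 back to 9: the aldehyde is converted with Ac2O and catalytic H2SO4 at 0 °C into the stable, purifiable geminal diacetate 2-[3-(benzyloxy)-5-methoxyphenyl]ethane-1,1-diyl diacetate F4. One acetoxy group is then exchanged for bromide with bromotrimethylsilane in CH2Cl2 at 0 °C, by analogy with the conversion of anomeric acetates into glycosyl bromides. This gives 9 with only a volatile silyl ester beside it and without free acyl bromide.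

**Step 3.** Self-condensation (aldol) and air oxidation of the enolisable arylacetaldehyde can occur during the warm acidic hydrolysis and the isolation. Fallback, from 3 back to 5: Corey-Chaykovsky epoxidation of 3 with Me3S+ I− and KOtBu in DMSO gives 2-[3-(benzyloxy)-5-methoxyphenyl]oxirane F5. Meinwald rearrangement of F5 with catalytic ZnBr2 in CH2Cl2 gives 5 under anhydrous conditions, in the solvent and with the Lewis acid of step 5, so that 5 can be acylated without isolation.

**Step 8.** The radical oxidant may attack an ortho position, or the phenoxyl radical may couple with itself, because the para carbon is flanked by two substituents. If the pH drifts upward, the acetate may be hydrolysed or eliminated. Fallback, from 11 back to 12: two-electron oxidation with PhI(OAc)2 (2 equiv) in methanol at 0 °C gives the quinone monoketal (2R)-1-(5,6,6-trimethoxy-3-oxocyclohexa-1,4-dien-1-yl)tridecan-2-yl acetate F6. Brief hydrolysis of the ketal with dilute aqueous acid in acetone then gives 12.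

## Further compounds

F1 | step 6 | undecylmagnesium bromide | CCCCCCCCCCC[Mg]Br
F2 | step 6 | diundecylzinc | CCCCCCCCCCC[Zn]CCCCCCCCCCC
F3 | step 6 | (2R)-1-[3-(benzyloxy)-5-methoxyphenyl]tridecan-2-ol | CCCCCCCCCCC[C@H](Cc1cc(OC)cc(OCc2ccccc2)c1)O
F4 | step 5 | 2-[3-(benzyloxy)-5-methoxyphenyl]ethane-1,1-diyl diacetate | CC(=O)OC(Cc1cc(OC)cc(OCc2ccccc2)c1)OC(C)=O
F5 | step 3 | 2-[3-(benzyloxy)-5-methoxyphenyl]oxirane (racemic) | COc1cc(OCc2ccccc2)cc(C2CO2)c1
F6 | step 8 | (2R)-1-(5,6,6-trimethoxy-3-oxocyclohexa-1,4-dien-1-yl)tridecan-2-yl acetate | CCCCCCCCCCC[C@H](CC1=CC(=O)C=C(OC)C1(OC)OC)OC(C)=O
A1 | alternative 1 | methyl 6-[(2R)-2-[(tert-butyldimethylsilyl)oxy]tridecyl]-2,4-dihydroxybenzoate | CCCCCCCCCCC[C@H](Cc1cc(O)cc(O)c1C(=O)OC)O[Si](C)(C)C(C)(C)C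
A2 | alternative 1 | methyl (9R)-9-[(tert-butyldimethylsilyl)oxy]-3,5,7-trioxoicosanoate | CCCCCCCCCCC[C@H](CC(=O)CC(=O)CC(=O)CC(=O)OC)O[Si](C)(C)C(C)(C)C
A3 | alternative 2 | (2R)-1-(3-hydroxy-5-methoxyphenyl)tridecan-2-yl acetate | CCCCCCCCCCC[C@H](Cc1cc(O)cc(OC)c1)OC(C)=O
A4 | alternative 2 | (2R)-1-(3-oxocyclobut-1-en-1-yl)tridecan-2-yl acetate | CCCCCCCCCCC[C@H](CC1=CC(=O)C1)OC(C)=O
A5 | alternative 2 | methoxyethyne | COC#C
A6 | alternative 3 | 2-[(2R)-1-[3-(benzyloxy)-5-methoxyphenyl]tridecan-2-yl]-4,4,5,5-tetramethyl-1,3,2-dioxaborolane | CCCCCCCCCCC[C@H](Cc1cc(OC)cc(OCc2ccccc2)c1)B1OC(C)(C)C(C)(C)O1
A7 | alternative 3 | dodecyl N,N-di(propan-2-yl)carbamate | CCCCCCCCCCCCOC(=O)N(C(C)C)C(C)C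
A8 | alternative 3 | 2-{[3-(benzyloxy)-5-methoxyphenyl]methyl}-4,4,5,5-tetramethyl-1,3,2-dioxaborolane | COc1cc(OCc2ccccc2)cc(CB2OC(C)(C)C(C)(C)O2)c1
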